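**Plan**
Retrosynthesis: the side-chain aldol bond (carbinol carbon to the α-methyl carbon) is cut first, giving pentan-3-one and a 2-substituted propenal. Then the oxirane oxygen is removed, the cyclohexadiene is opened by retro-6π at ring bond C4–C5, and the resulting (2E,4Z,6E)-triene is cut on both sides of its central C(CH3)=CH unit, i.e. at ring bond C2–C3 and at the oxirane C1–C6 bond.
Enabling feature: in the 7-oxabicyclo[4.1.0]hept-2-ene, C2 (the C-methyl alkene carbon) and C1 (the oxirane CH) are a two-carbon propyne unit that sits between two sp2 carbons in the open-chain valence isomer of the six-membered ring. cis-1,2-Diborylpropene supplies this unit with the Z geometry that ring closure needs.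
Forward: a pyranone alkenyl iodide (7 steps) and a dienyl iodide (3 steps) are joined to the diborylpropene in a one-pot double Suzuki coupling. Heat then closes the carbocycle, epoxidation forms the oxirane ring, and desilylation, oxidation and an aldol addition finish the side chain.
Stereochemistry: alkene geometries come from anti-carbomagnesiation, syn-hydrozirconation and syn-diboration. Disrotatory closure makes the C4 and C5 substituents cis. A Shi epoxidation run as a kinetic resolution fixes the absolute configuration of the ring and both oxirane carbons, and a reagent-controlled syn-aldol sets the carbinol and α-methyl centres.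

Key step: step 12

Remark: compound 21 is formed as a racemate; its name and SMILES show the enantiomer that step 14 carries on.

**Step 1**
Reactants: 1 3-(trimethylsilyl)prop-2-yn-1-ol
Product: 3 (2E)-2-methyl-3-(trimethylsilyl)prop-2-en-1-ol, via cyclic alkenylmagnesium alkoxide 2 (not isolated)
Conditions: MeMgCl (3 equiv), CuI (10 mol %), THF, 0 °C to 40 °C; aq NH4Cl
Reagents that add atoms: methylmagnesium chloride, C[Mg]Cl
Why: Copper-catalysed anti-carbomagnesiation of a propargylic alcohol: the magnesium alkoxide directs methyl to C2 and magnesium to the silyl-bearing carbon in a five-membered chelate, so that protonation leaves silicon cis to the new methyl group and fixes the E alkene.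

**Step 2**
Reactants: 3 (2E)-2-methyl-3-(trimethylsilyl)prop-2-en-1-ol
Product: 4 (2E)-2-methyl-3-(trimethylsilyl)prop-2-enal
Conditions: MnO2 (activated, excess), CH2Cl2, rt
Reagents that add atoms: none
Why: Oxidation of a primary allylic alcohol on MnO2 leaves the vinylsilane and its geometry untouched.

**Step 3**
Reactants: 4 (2E)-2-methyl-3-(trimethylsilyl)prop-2-enal; 5 ethyl 2-methyl-3-oxopentanoate
Product: 7 ethyl (6E)-5-hydroxy-2,4,6-trimethyl-3-oxo-7-(trimethylsilyl)hept-6-enoate (diastereomer mixture), via dianion of the keto ester 6 (not isolated)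
Conditions: 5, NaH (1.1 equiv), THF, 0 °C; n-BuLi (1.05 equiv), 0 °C; then 4, −78 °C; aq NH4Cl
Reagents that add atoms: none
Why: Aldol addition of a β-keto ester dianion, whose γ-carbanion is the more nucleophilic site and adds 1,2 to the enal; the new stereocentres are erased in steps 4 and 5.

**Step 4**
Reactants: 7 ethyl (6E)-5-hydroxy-2,4,6-trimethyl-3-oxo-7-(trimethylsilyl)hept-6-enoate
Product: 8 ethyl (6E)-2,4,6-trimethyl-3,5-dioxo-7-(trimethylsilyl)hept-6-enoate
Conditions: Dess–Martin periodinane, NaHCO3, CH2Cl2, rt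
Reagents that add atoms: none
Why: Dess–Martin oxidation turns the β-hydroxy ketone into the 3,5-dioxo ester under neutral conditions.

**Step 5**
Reactants: 8 ethyl (6E)-2,4,6-trimethyl-3,5-dioxo-7-(trimethylsilyl)hept-6-enoate
Product: 9 4-hydroxy-3,5-dimethyl-6-[(1E)-1-(trimethylsilyl)prop-1-en-2-yl]-2H-pyran-2-one
Conditions: DBU (1.5 equiv), PhMe, 60 °C; aq HCl
Reagents that add atoms: none
Why: Base-induced lactonisation of a 3,5-dioxo ester (the C5 enolate oxygen attacks the ester carbonyl, 6-exo-trig, with loss of ethoxide) gives the 4-hydroxy-2-pyranone, and the vinylsilane, unlike a vinyl iodide, offers the enolate no leaving group for a competing vinylic substitution.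

**Step 6**
Reactants: 9 4-hydroxy-3,5-dimethyl-6-[(1E)-1-(trimethylsilyl)prop-1-en-2-yl]-2H-pyran-2-one
Product: 10 2-methoxy-3,5-dimethyl-6-[(1E)-1-(trimethylsilyl)prop-1-en-2-yl]-4H-pyran-4-one
Conditions: MeOTf (1.5 equiv), CH2Cl2, 0 °C to rt; aq NaHCO3
Reagents that add atoms: methyl trifluoromethanesulfonate, COS(=O)(=O)C(F)(F)F
Why: O-Methylation of a 4-hydroxy-2-pyranone with a hard alkylating agent takes place at the lactone carbonyl oxygen, and deprotonation of the resulting pyrylium salt gives the 2-methoxy-4-pyranone.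

**Step 7**
Reactants: 10 2-methoxy-3,5-dimethyl-6-[(1E)-1-(trimethylsilyl)prop-1-en-2-yl]-4H-pyran-4-one
Product: 11 6-[(1E)-1-iodoprop-1-en-2-yl]-2-methoxy-3,5-dimethyl-4H-pyran-4-one
Conditions: NIS (1.3 equiv), (CF3)2CHOH, 0 °C, dark
Reagents that add atoms: N-iodosuccinimide, O=C1CCC(=O)N1I
Why: Iododesilylation of a vinylsilane (ipso attack of the iodonium source, then loss of silicon from the β-silyl cation) replaces silicon by iodine with retention of the alkene geometry.

**Step 8**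
Reactants: 12 2-bromoprop-2-en-1-ol
Product: 13 [(2-bromoprop-2-en-1-yl)oxy](tert-butyl)dimethylsilane
Conditions: TBSCl, imidazole, CH2Cl2, rt
Reagents that add atoms: tert-butyldimethylsilyl chloride, CC(C)(C)[Si](C)(C)Cl
Why: Silylation of a primary alcohol with a silyl chloride and imidazole.

**Step 9**
Reactants: 13 [(2-bromoprop-2-en-1-yl)oxy](tert-butyl)dimethylsilane; 14 propyne
Product: 15 tert-butyl(dimethyl)[(2-methylidenepent-3-yn-1-yl)oxy]silane
Conditions: Pd(PPh3)2Cl2 (3 mol %), CuI (6 mol %), i-Pr2NH, THF, 14 (excess), 0 °C to rt, sealed vessel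
Reagents that add atoms: none
Why: Sonogashira coupling of a 2-bromo-1-alkene with a terminal alkyne.

**Step 10**
Reactants: 15 tert-butyl(dimethyl)[(2-methylidenepent-3-yn-1-yl)oxy]silane
Product: 17 tert-butyl{[(3E)-4-iodo-2-methylidenepent-3-en-1-yl]oxy}dimethylsilane, via alkenylzirconocene chloride 16 (not isolated)
Conditions: Cp2Zr(H)Cl (1.5 equiv), THF, rt to 40 °C, dark; then I2, THF, 0 °C
Reagents that add atoms: iodine, II
Why: Hydrozirconation adds Zr–H syn across the 2-alkyne and, after equilibration with excess Cp2Zr(H)Cl, places zirconium on the less hindered methyl-bearing carbon, and iodinolysis of the C–Zr bond with retention gives the E iodide; the bulky silyl ether prevents oxygen-directed addition to the other alkyne carbon.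

**Step 11**
Reactants: 14 propyne
Product: 18 2,2'-[(1E)-prop-1-ene-1,2-diyl]bis(4,4,5,5-tetramethyl-1,3,2-dioxaborolane) (the two boron atoms cis)
Conditions: B2pin2, Pt(PPh3)4 (3 mol %), DMF, 80 °C, sealed vessel
Reagents that add atoms: bis(pinacolato)diboron, CC1(C)OB(OC1(C)C)B1OC(C)(C)C(C)(C)O1
Why: Pt(PPh3)4-catalysed diboration of a terminal alkyne is a syn addition (oxidative addition of the B–B bond, insertion, reductive elimination), so both boron atoms stand on the same side of the alkene.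

**Step 12**
Reactants: 18 2,2'-[(1E)-prop-1-ene-1,2-diyl]bis(4,4,5,5-tetramethyl-1,3,2-dioxaborolane); 17 tert-butyl{[(3E)-4-iodo-2-methylidenepent-3-en-1-yl]oxy}dimethylsilane; 11 6-[(1E)-1-iodoprop-1-en-2-yl]-2-methoxy-3,5-dimethyl-4H-pyran-4-one
Product: 20 6-[(2E,4Z,6E)-8-({[tert-butyl(dimethyl)silyl]oxy}methyl)-4,6-dimethylnona-2,4,6,8-tetraen-2-yl]-2-methoxy-3,5-dimethyl-4H-pyran-4-one, via dienylboronate 19 (not isolated)
Conditions: 18 (1.05 equiv), 17 (1.0 equiv), Pd(dppf)Cl2 (5 mol %), aq K3PO4, THF, 25 °C, dark; then 11 (1.1 equiv), Pd(OAc)2 (5 mol %), SPhos (10 mol %), aq K3PO4, 45 °C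
Reagents that add atoms: none
Why: Two Suzuki–Miyaura couplings run in one flask, each by oxidative addition of an alkenyl iodide to zerovalent palladium, base-assisted transmetalation of an alkenyl–boron bond and reductive elimination. The closest known reaction type is the stepwise, site-selective coupling of 1,2-diboryl-1-alkenes made from terminal alkynes, in which the terminal C–B bond reacts first. No ring is closed and no stereocentre is formed here; the step fixes three alkene geometries, each carried over with retention from 17, 18 and 11, so that the central alkene has its two new substituents cis, as the ring closure of step 13 requires. The selectivity needed is the order of the two C–B bonds: it is secured by the steric difference between the terminal CH–B and the methyl-substituted internal C–B bond, by adding the more hindered iodide 17 first at room temperature in one equivalent, and by bringing in iodide 11 with the more active Pd(OAc)2/SPhos catalyst only afterwards. Phosphate base and 45 °C are chosen to spare the methoxypyranone and to keep the tetraene from cyclising or isomerising before it is isolated.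

**Step 13**
Reactants: 20 6-[(2E,4Z,6E)-8-({[tert-butyl(dimethyl)silyl]oxy}methyl)-4,6-dimethylnona-2,4,6,8-tetraen-2-yl]-2-methoxy-3,5-dimethyl-4H-pyran-4-one
Product: 21 rac-6-[(1R,6R)-6-(3-{[tert-butyl(dimethyl)silyl]oxy}prop-1-en-2-yl)-1,3,5-trimethylcyclohexa-2,4-dien-1-yl]-2-methoxy-3,5-dimethyl-4H-pyran-4-one
Conditions: PhMe (degassed), BHT (cat.), 130 °C, sealed tube, dark
Reagents that add atoms: none
Why: Thermal 6π electrocyclisation of the (2E,4Z,6E)-triene is disrotatory, so the two outward substituents (the pyranonyl group on chain C2 and the propenyl group on chain C7) end up cis on the new cyclohexadiene, which sets the relative configuration of the quaternary carbon and its neighbour; the product is racemic.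

**Step 14**
Reactants: 21 rac-6-[(1R,6R)-6-(3-{[tert-butyl(dimethyl)silyl]oxy}prop-1-en-2-yl)-1,3,5-trimethylcyclohexa-2,4-dien-1-yl]-2-methoxy-3,5-dimethyl-4H-pyran-4-one
Product: 22 6-[(1R,4R,5R,6S)-5-(3-{[tert-butyl(dimethyl)silyl]oxy}prop-1-en-2-yl)-2,4,6-trimethyl-7-oxabicyclo[4.1.0]hept-2-en-4-yl]-2-methoxy-3,5-dimethyl-4H-pyran-4-one
Conditions: D-fructose-derived Shi ketone (1,2:4,5-di-O-isopropylidene-β-D-erythro-2,3-hexodiulo-2,6-pyranose, 0.3 equiv), Oxone (KHSO5, 0.6 equiv), K2CO3, Bu4NHSO4 (cat.), Na2B4O7/Na2EDTA buffer, MeCN–CH2(OMe)2–H2O, 0 °C, stopped near half conversion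
Reagents that add atoms: potassium peroxymonosulfate (active salt of Oxone), [K+].[O-]S(=O)(=O)OO
Why: Shi asymmetric epoxidation used as a kinetic resolution of a 1,6-disubstituted cyclohexene: the dioxirane of the D-fructose-derived ketone delivers oxygen through a spiro transition state to the face of the less hindered ring alkene that is anti to the neighbouring propenyl substituent only in the (1R,6R) enantiomer, so this enantiomer should be epoxidised faster and both oxirane stereocentres are set by matched catalyst and substrate preference, while the alkene next to the quaternary carbon, the 1,1-disubstituted alkene and the electron-poor pyranone should react more slowly.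

**Step 15**
Reactants: 22 6-[(1R,4R,5R,6S)-5-(3-{[tert-butyl(dimethyl)silyl]oxy}prop-1-en-2-yl)-2,4,6-trimethyl-7-oxabicyclo[4.1.0]hept-2-en-4-yl]-2-methoxy-3,5-dimethyl-4H-pyran-4-one
Product: 23 6-[(1R,4R,5R,6S)-5-(3-hydroxyprop-1-en-2-yl)-2,4,6-trimethyl-7-oxabicyclo[4.1.0]hept-2-en-4-yl]-2-methoxy-3,5-dimethyl-4H-pyran-4-one
Conditions: Bu4NF, THF, 0 °C
Reagents that add atoms: none
Why: Fluoride cleavage of the primary silyl ether, to which the oxirane and the pyranone should be inert at 0 °C.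

**Step 16**
Reactants: 23 6-[(1R,4R,5R,6S)-5-(3-hydroxyprop-1-en-2-yl)-2,4,6-trimethyl-7-oxabicyclo[4.1.0]hept-2-en-4-yl]-2-methoxy-3,5-dimethyl-4H-pyran-4-one
Product: 24 2-[(1R,4R,5S,6S)-4-(6-methoxy-3,5-dimethyl-4-oxo-4H-pyran-2-yl)-2,4,6-trimethyl-7-oxabicyclo[4.1.0]hept-2-en-5-yl]prop-2-enal
Conditions: Dess–Martin periodinane, NaHCO3, CH2Cl2, 0 °C to rt
Reagents that add atoms: none
Why: Buffered Dess–Martin oxidation converts the primary allylic alcohol into the 2-substituted propenal without acid that could open the vinyl oxirane.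

**Step 17**
Reactants: 24 2-[(1R,4R,5S,6S)-4-(6-methoxy-3,5-dimethyl-4-oxo-4H-pyran-2-yl)-2,4,6-trimethyl-7-oxabicyclo[4.1.0]hept-2-en-5-yl]prop-2-enal; 25 pentan-3-one
Product: 27 6-[(1R,4R,5R,6S)-5-[(3R,4R)-3-hydroxy-4-methyl-5-oxohept-1-en-2-yl]-2,4,6-trimethyl-7-oxabicyclo[4.1.0]hept-2-en-4-yl]-2-methoxy-3,5-dimethyl-4H-pyran-4-one, via Z-enol diisopinocampheylborinate 26 (not isolated)
Conditions: 25 (1.5 equiv), (+)-Ipc2BOTf (prepared from (−)-α-pinene, 1.3 equiv), i-Pr2NEt (1.6 equiv), CH2Cl2, −78 °C; then 24, −78 to −20 °C; pH 7 buffer, MeOH, H2O2, 0 °C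
Reagents that add atoms: none
Why: Paterson syn-aldol reaction: Ipc2BOTf/i-Pr2NEt gives the Z enol borinate of pentan-3-one, which adds through a chair (Zimmerman–Traxler) transition state to give the syn relation of hydroxyl and methyl, while the isopinocampheyl ligands from (−)-α-pinene should direct the enolate to the Re face of the aldehyde and so set both new centres as R; any minor ring enantiomer left from step 14 becomes a separable diastereomer.

**Compound list**
1 | 3-(trimethylsilyl)prop-2-yn-1-ol | C[Si](C)(C)C#CCO | starting material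
2 | 4-methyl-3-(trimethylsilyl)-2,5-dihydro-1,2-oxamagnesole (cyclic alkenylmagnesium alkoxide) | C[Si](C)(C)C1=C(C)CO[Mg]1 | intermediate
3 | (2E)-2-methyl-3-(trimethylsilyl)prop-2-en-1-ol | C[Si](C)(C)/C=C(\C)CO | intermediate
4 | (2E)-2-methyl-3-(trimethylsilyl)prop-2-enal | C[Si](C)(C)/C=C(\C)C=O | intermediate
5 | ethyl 2-methyl-3-oxopentanoate | CCOC(=O)C(C)C(=O)CC | starting material
6 | sodium lithium dienolate (dianion) of ethyl 2-methyl-3-oxopentanoate | CCOC([O-])=C(C)C([O-])=CC.[Na+].[Li+] | intermediate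
7 | ethyl (6E)-5-hydroxy-2,4,6-trimethyl-3-oxo-7-(trimethylsilyl)hept-6-enoate (diastereomer mixture) | CCOC(=O)C(C)C(=O)C(C)C(O)/C(C)=C/[Si](C)(C)C | intermediate
8 | ethyl (6E)-2,4,6-trimethyl-3,5-dioxo-7-(trimethylsilyl)hept-6-enoate | CCOC(=O)C(C)C(=O)C(C)C(=O)/C(C)=C/[Si](C)(C)C | intermediate
9 | 4-hydroxy-3,5-dimethyl-6-[(1E)-1-(trimethylsilyl)prop-1-en-2-yl]-2H-pyran-2-one | CC1=C(O)C(C)=C(/C(C)=C/[Si](C)(C)C)OC1=O | intermediate
10 | 2-methoxy-3,5-dimethyl-6-[(1E)-1-(trimethylsilyl)prop-1-en-2-yl]-4H-pyran-4-one | COc1oc(/C(C)=C/[Si](C)(C)C)c(C)c(=O)c1C | intermediate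
11 | 6-[(1E)-1-iodoprop-1-en-2-yl]-2-methoxy-3,5-dimethyl-4H-pyran-4-one | COc1oc(/C(C)=C/I)c(C)c(=O)c1C | intermediate
12 | 2-bromoprop-2-en-1-ol | C=C(Br)CO | starting material
13 | [(2-bromoprop-2-en-1-yl)oxy](tert-butyl)dimethylsilane | C=C(Br)CO[Si](C)(C)C(C)(C)C | intermediate
14 | propyne | CC#C | starting material
15 | tert-butyl(dimethyl)[(2-methylidenepent-3-yn-1-yl)oxy]silane | CC#CC(=C)CO[Si](C)(C)C(C)(C)C | intermediate
16 | chlorobis(cyclopentadienyl){(2E)-5-[tert-butyl(dimethyl)silyl]oxy-4-methylidenepent-2-en-2-yl}zirconium | C/C(=C\C(=C)CO[Si](C)(C)C(C)(C)C)[Zr](Cl)(C1C=CC=C1)C1C=CC=C1 | intermediate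
17 | tert-butyl{[(3E)-4-iodo-2-methylidenepent-3-en-1-yl]oxy}dimethylsilane | C/C(I)=C\C(=C)CO[Si](C)(C)C(C)(C)C | intermediate
18 | 2,2'-[(1E)-prop-1-ene-1,2-diyl]bis(4,4,5,5-tetramethyl-1,3,2-dioxaborolane) (boron atoms cis) | C/C(B1OC(C)(C)C(C)(C)O1)=C/B1OC(C)(C)C(C)(C)O1 | intermediate
19 | tert-butyl(dimethyl){[(3E,5E)-4-methyl-2-methylidene-6-(4,4,5,5-tetramethyl-1,3,2-dioxaborolan-2-yl)hepta-3,5-dien-1-yl]oxy}silane | C=C(CO[Si](C)(C)C(C)(C)C)/C=C(\C)/C=C(/C)B1OC(C)(C)C(C)(C)O1 | intermediate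
20 | 6-[(2E,4Z,6E)-8-({[tert-butyl(dimethyl)silyl]oxy}methyl)-4,6-dimethylnona-2,4,6,8-tetraen-2-yl]-2-methoxy-3,5-dimethyl-4H-pyran-4-one | C=C(CO[Si](C)(C)C(C)(C)C)/C=C(\C)/C=C(/C)\C=C(/C)c1oc(OC)c(C)c(=O)c1C | intermediate
21 | rac-6-[(1R,6R)-6-(3-{[tert-butyl(dimethyl)silyl]oxy}prop-1-en-2-yl)-1,3,5-trimethylcyclohexa-2,4-dien-1-yl]-2-methoxy-3,5-dimethyl-4H-pyran-4-one (racemate, productive enantiomer drawn) | C=C(CO[Si](C)(C)C(C)(C)C)[C@H]1C(C)=CC(C)=C[C@@]1(C)c1oc(OC)c(C)c(=O)c1C | intermediate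
22 | 6-[(1R,4R,5R,6S)-5-(3-{[tert-butyl(dimethyl)silyl]oxy}prop-1-en-2-yl)-2,4,6-trimethyl-7-oxabicyclo[4.1.0]hept-2-en-4-yl]-2-methoxy-3,5-dimethyl-4H-pyran-4-one | C=C(CO[Si](C)(C)C(C)(C)C)[C@H]1[C@]2(C)O[C@@H]2C(C)=C[C@@]1(C)c1oc(OC)c(C)c(=O)c1C | intermediate
23 | 6-[(1R,4R,5R,6S)-5-(3-hydroxyprop-1-en-2-yl)-2,4,6-trimethyl-7-oxabicyclo[4.1.0]hept-2-en-4-yl]-2-methoxy-3,5-dimethyl-4H-pyran-4-one | C=C(CO)[C@H]1[C@]2(C)O[C@@H]2C(C)=C[C@@]1(C)c1oc(OC)c(C)c(=O)c1C | intermediate
24 | 2-[(1R,4R,5S,6S)-4-(6-methoxy-3,5-dimethyl-4-oxo-4H-pyran-2-yl)-2,4,6-trimethyl-7-oxabicyclo[4.1.0]hept-2-en-5-yl]prop-2-enal | C=C(C=O)[C@H]1[C@]2(C)O[C@@H]2C(C)=C[C@@]1(C)c1oc(OC)c(C)c(=O)c1C | intermediate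
25 | pentan-3-one | CCC(=O)CC | starting material
26 | (2Z)-pent-2-en-3-yl diisopinocampheylborinate (isopinocampheyl groups from (−)-α-pinene) | C/C=C(/CC)OB([C@H]1C[C@H]2C[C@@H]([C@@H]1C)C2(C)C)[C@H]1C[C@H]2C[C@@H]([C@@H]1C)C2(C)C | intermediate
27 | 6-[(1R,4R,5R,6S)-5-[(3R,4R)-3-hydroxy-4-methyl-5-oxohept-1-en-2-yl]-2,4,6-trimethyl-7-oxabicyclo[4.1.0]hept-2-en-4-yl]-2-methoxy-3,5-dimethyl-4H-pyran-4-one | C=C([C@H](O)[C@@H](C)C(=O)CC)[C@H]1[C@]2(C)O[C@@H]2C(C)=C[C@@]1(C)c1oc(OC)c(C)c(=O)c1C | target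

**Totals**
Total step count: 17
Longest linear sequence: 13 steps (steps 1–7, then 12–17)

**Three steps most likely to fail**

Step 12. The two carbon–boron bonds of 18 may not be told apart cleanly, or the hindered internal alkenylboronate 19 may lose boron by protodeboronation before the second, slower coupling. The fallback sets out from 14, 17 and 11 and comes back at 20. It inverts the polarity at the second junction and makes the two bonds in separate flasks. Propyne 14 is bromoborated with BBr3 (syn addition, CH2Cl2, −78 °C) to (Z)-(2-bromoprop-1-en-1-yl)dibromoborane F1, which pinacol converts into 2-[(1Z)-2-bromoprop-1-en-1-yl]-4,4,5,5-tetramethyl-1,3,2-dioxaborolane F2. Suzuki coupling of the C–B bond of F2 with iodide 17 at room temperature gives the dienyl bromide {[(3E,5Z)-6-bromo-4-methyl-2-methylidenehepta-3,5-dien-1-yl]oxy}(tert-butyl)dimethylsilane F3; the C–I bond of 17 should add to zerovalent palladium before the C–Br bond of F2. Iodide 11 is converted by Miyaura borylation (B2pin2, Pd(dppf)Cl2, KOAc) into the alkenylboronate 2-methoxy-3,5-dimethyl-6-[(1E)-1-(4,4,5,5-tetramethyl-1,3,2-dioxaborolan-2-yl)prop-1-en-2-yl]-4H-pyran-4-one F4. A Suzuki coupling of F3 with F4 then gives 20.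

Step 14. The two enantiomers of 21 may react at rates that differ too little, or oxygen may also be delivered to the ring alkene next to the quaternary carbon. The fallback sets out from 21 and comes back at 27. Racemic 21 is epoxidised with mCPBA/NaHCO3, which under substrate control should attack the same alkene anti to the C6 substituent; this gives 22 together with its (1S,4S,5S,6R) enantiomer F5. The pair is carried through steps 15 and 16 to 23 and 24 and their enantiomers, the (1S,4S,5S,6R) alcohol F6 and the (1S,4S,5R,6R) aldehyde F7. The reagent-controlled aldol of step 17 then gives 27 from 24 and the (1S,4S,5S,6R),(3R,4R) diastereomer F8 from F7, and chromatography separates the two.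

Step 17. The boron ligands may control the aldehyde face incompletely, or the boron Lewis acid may open the vinyl oxirane. The fallback sets out from 24 and comes back at 27. An auxiliary-controlled Evans syn-aldol of 24 with the Bu2BOTf/i-Pr2NEt-derived Z-enolate of (4R)-4-benzyl-3-propanoyl-1,3-oxazolidin-2-one gives the imide (4R)-4-benzyl-3-{(2R,3R)-3-hydroxy-4-[(1R,4R,5R,6S)-4-(6-methoxy-3,5-dimethyl-4-oxo-4H-pyran-2-yl)-2,4,6-trimethyl-7-oxabicyclo[4.1.0]hept-2-en-5-yl]-2-methylpent-4-enoyl}-1,3-oxazolidin-2-one F9. Me3Al/MeONHMe·HCl at 0 °C converts it into the corresponding Weinreb amide, (2R,3R)-3-hydroxy-N-methoxy-N,2-dimethyl-4-[(1R,4R,5R,6S)-4-(6-methoxy-3,5-dimethyl-4-oxo-4H-pyran-2-yl)-2,4,6-trimethyl-7-oxabicyclo[4.1.0]hept-2-en-5-yl]pent-4-enamide F10, and EtMgBr gives 27.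

Further compounds
F1 | step 12 | (Z)-(2-bromoprop-1-en-1-yl)dibromoborane | C/C(Br)=C/B(Br)Br
F2 | step 12 | 2-[(1Z)-2-bromoprop-1-en-1-yl]-4,4,5,5-tetramethyl-1,3,2-dioxaborolane | C/C(Br)=C/B1OC(C)(C)C(C)(C)O1
F3 | step 12 | {[(3E,5Z)-6-bromo-4-methyl-2-methylidenehepta-3,5-dien-1-yl]oxy}(tert-butyl)dimethylsilane | C=C(CO[Si](C)(C)C(C)(C)C)/C=C(\C)/C=C(/C)Br
F4 | step 12 | 2-methoxy-3,5-dimethyl-6-[(1E)-1-(4,4,5,5-tetramethyl-1,3,2-dioxaborolan-2-yl)prop-1-en-2-yl]-4H-pyran-4-one | COc1oc(/C(C)=C/B2OC(C)(C)C(C)(C)O2)c(C)c(=O)c1C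
F5 | step 14 | 6-[(1S,4S,5S,6R)-5-(3-{[tert-butyl(dimethyl)silyl]oxy}prop-1-en-2-yl)-2,4,6-trimethyl-7-oxabicyclo[4.1.0]hept-2-en-4-yl]-2-methoxy-3,5-dimethyl-4H-pyran-4-one (enantiomer of 22) | C=C(CO[Si](C)(C)C(C)(C)C)[C@@H]1[C@@]2(C)O[C@H]2C(C)=C[C@]1(C)c1oc(OC)c(C)c(=O)c1C
F6 | step 14 | 6-[(1S,4S,5S,6R)-5-(3-hydroxyprop-1-en-2-yl)-2,4,6-trimethyl-7-oxabicyclo[4.1.0]hept-2-en-4-yl]-2-methoxy-3,5-dimethyl-4H-pyran-4-one (enantiomer of 23) | C=C(CO)[C@@H]1[C@@]2(C)O[C@H]2C(C)=C[C@]1(C)c1oc(OC)c(C)c(=O)c1C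
F7 | step 14 | 2-[(1S,4S,5R,6R)-4-(6-methoxy-3,5-dimethyl-4-oxo-4H-pyran-2-yl)-2,4,6-trimethyl-7-oxabicyclo[4.1.0]hept-2-en-5-yl]prop-2-enal (enantiomer of 24) | C=C(C=O)[C@@H]1[C@@]2(C)O[C@H]2C(C)=C[C@]1(C)c1oc(OC)c(C)c(=O)c1C
F8 | step 14 | 6-[(1S,4S,5S,6R)-5-[(3R,4R)-3-hydroxy-4-methyl-5-oxohept-1-en-2-yl]-2,4,6-trimethyl-7-oxabicyclo[4.1.0]hept-2-en-4-yl]-2-methoxy-3,5-dimethyl-4H-pyran-4-one | C=C([C@H](O)[C@@H](C)C(=O)CC)[C@@H]1[C@@]2(C)O[C@H]2C(C)=C[C@]1(C)c1oc(OC)c(C)c(=O)c1C
F9 | step 17 | (4R)-4-benzyl-3-{(2R,3R)-3-hydroxy-4-[(1R,4R,5R,6S)-4-(6-methoxy-3,5-dimethyl-4-oxo-4H-pyran-2-yl)-2,4,6-trimethyl-7-oxabicyclo[4.1.0]hept-2-en-5-yl]-2-methylpent-4-enoyl}-1,3-oxazolidin-2-one | C=C([C@H](O)[C@@H](C)C(=O)N1C(=O)OC[C@H]1Cc1ccccc1)[C@H]1[C@]2(C)O[C@@H]2C(C)=C[C@@]1(C)c1oc(OC)c(C)c(=O)c1C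
F10 | step 17 | (2R,3R)-3-hydroxy-N-methoxy-N,2-dimethyl-4-[(1R,4R,5R,6S)-4-(6-methoxy-3,5-dimethyl-4-oxo-4H-pyran-2-yl)-2,4,6-trimethyl-7-oxabicyclo[4.1.0]hept-2-en-5-yl]pent-4-enamide | C=C([C@H](O)[C@@H](C)C(=O)N(C)OC)[C@H]1[C@]2(C)O[C@@H]2C(C)=C[C@@]1(C)c1oc(OC)c(C)c(=O)c1C
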